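**Plan**
Numbering: dihydrobenzofuran O1, C2, C3, C3a, C4–C7, C7a. C9 is the CH2O carbon on C3, and C9' is the terminal CH2O carbon of the propyl chain on C5.
Cuts: first the two acyl–O bonds (p-coumaroyl on O–C9, feruloyl on O–C9'), then C3–C3a together with C9–O, and last the O1–C2 ether bond. This leaves an iodinated dihydroconiferyl unit, a coniferyl unit, two cinnamic acids and a nitroxide.
Enabling feature: in the ring O1–C2–C3–C3a–C7a, C3 joins benzo carbon C3a to the exocyclic oxygenated carbon C9 and lies next to C2, which bears O1 and the guaiacyl ring. An sp2 radical at C3a, a C3=C9 vinyl group on C2 and an oxygen-centred radical trap map directly onto this array.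
Forward: the two C6–C3 halves are joined at O1–C2 by a branched-selective allylic etherification, and the dihydrofuran ring, the only ring made, closes in the radical step. The feruloyl chain goes on at C9' while the nitroxide residue still masks O–C9; the N–O bond is then cut, C9–OH is coumaroylated and the three phenols are freed.
Stereochemistry: C2 (R) comes from the chiral iridium catalyst, C3 (S) from 1,2-induction by C2 in the ring closure (2,3-trans), and both E alkenes from the cinnamic acids.

Key step: step 8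

Assumption: L* is whichever enantiomer of the matched (1,1'-binaphthalene-2,2'-diyl) N,N-bis(1-phenylethyl)phosphoramidite (Sa,Sc,Sc or Ra,Rc,Rc, both sold) gives the R ether. The sense of induction is to be confirmed on the first batch, and dihydroconiferyl alcohol is taken as purchasable.

Step 1
Reactants: 1 dihydroconiferyl alcohol
Product: 2 4-(3-hydroxypropyl)-2-iodo-6-methoxyphenol
Conditions: NaI, NaOH, aq NaOCl (slow addition), MeOH, 0 °C
Reagents that add atoms: sodium iodide [Na+].[I-]
Why: Electrophilic aromatic iodination of the phenoxide by hypoiodite made in situ goes ortho or para to the oxygen, and since the para and one ortho position are occupied only the C–H that becomes C3a should react.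

Step 2
Reactants: 2 4-(3-hydroxypropyl)-2-iodo-6-methoxyphenol
Product: 3 4-[3-(tert-butyldimethylsilyloxy)propyl]-2-iodo-6-methoxyphenol
Conditions: TBSCl (1.05 equiv), imidazole, CH2Cl2, 0 °C
Reagents that add atoms: tert-butyldimethylsilyl chloride CC(C)(C)[Si](C)(C)Cl
Why: Imidazole-promoted silylation should favour the unhindered primary alcohol over a phenol flanked by iodine and methoxy.

Step 3
Reactants: 4 (E)-ferulic acid
Product: 6 (E)-4-O-TIPS-ferulic acid, via TIPS ester 5 (not isolated)
Conditions: TIPSCl (2.3 equiv), imidazole, DMF, rt; crude in AcOH–THF–H2O (3:1:1), 40 °C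
Reagents that add atoms: triisopropylsilyl chloride CC(C)[Si](Cl)(C(C)C)C(C)C
Why: Exhaustive silylation followed by mild acid hydrolysis relies on silyl esters being far more labile than aryl TIPS ethers, which resist aqueous acid.

Step 4
Reactants: 6 (E)-4-O-TIPS-ferulic acid
Product: 8 (E)-4-O-TIPS-coniferyl alcohol, via mixed anhydride 7 (not isolated)
Conditions: i-BuOCOCl, N-methylmorpholine, THF, −15 °C; then NaBH4, H2O, −15 to 0 °C
Reagents that add atoms: none
Why: Reduction of a carboxylic acid through its mixed carbonic anhydride with NaBH4 should occur 1,2 at the activated carbonyl at low temperature and leave the conjugated alkene and the aryl silyl ether intact.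

Step 5
Reactants: 8 (E)-4-O-TIPS-coniferyl alcohol
Product: 9 tert-butyl (E)-3-[3-methoxy-4-(triisopropylsilyloxy)phenyl]allyl carbonate
Conditions: Boc2O, DMAP (10 mol %), CH2Cl2, 0 °C to rt
Reagents that add atoms: di-tert-butyl dicarbonate CC(C)(C)OC(=O)OC(=O)OC(C)(C)C
Why: DMAP-catalysed O-tert-butoxycarbonylation of a primary allylic alcohol is routine and installs a leaving group that later releases only hindered tert-butoxide.

Step 6
Reactants: 10 (E)-p-coumaric acid
Product: 12 (E)-4-O-TIPS-p-coumaric acid, via TIPS ester 11 (not isolated)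
Conditions: TIPSCl (2.3 equiv), imidazole, DMF, rt; crude in AcOH–THF–H2O (3:1:1), 40 °C
Reagents that add atoms: triisopropylsilyl chloride CC(C)[Si](Cl)(C(C)C)C(C)C
Why: The same silylation and selective silyl ester hydrolysis as in step 3 should give the phenol-protected acid.

Step 7
Reactants: 3 4-[3-(tert-butyldimethylsilyloxy)propyl]-2-iodo-6-methoxyphenol; 9 tert-butyl (E)-3-[3-methoxy-4-(triisopropylsilyloxy)phenyl]allyl carbonate
Product: 14 (R)-2-iodo-6-methoxy-4-(3-TBSO-propyl)phenyl 1-[3-methoxy-4-(TIPSO)phenyl]allyl ether, via lithium aryloxide 13 (not isolated)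
Conditions: 3, LiOt-Bu (1.0 equiv), THF, 0 °C; then 9, [Ir(cod)Cl]2 (2 mol %), L* (4 mol %, pre-activated with n-PrNH2), THF, rt
Reagents that add atoms: none
Why: In this iridium-catalysed asymmetric allylic etherification the cyclometalated Ir–phosphoramidite ionises 9 to an η3-allyl complex that 13 attacks at the aryl-bearing terminus anti to the metal, so the ligand fixes the face and sets C2 as R, while the released tert-butoxide is too hindered to compete or to attack the silyl ethers.

Step 8
Reactants: 14 (R)-2-iodo-6-methoxy-4-(3-TBSO-propyl)phenyl 1-[3-methoxy-4-(TIPSO)phenyl]allyl ether; 15 TEMPO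
Product: 16 (2R,3S)-7-methoxy-2-[3-methoxy-4-(TIPSO)phenyl]-3-[(2,2,6,6-tetramethylpiperidin-1-yl)oxymethyl]-5-(3-TBSO-propyl)-2,3-dihydrobenzofuran
Conditions: Bu3SnH and TEMPO (each in portions, excess), degassed toluene, high dilution, 65 °C
Reagents that add atoms: none
Why: Hydrogen transfer from Bu3SnH to TEMPO feeds Bu3Sn radicals that abstract iodine from C3a of 14, the σ-aryl radical adds to the inner vinyl carbon in a 5-exo-trig closure that makes C3–C3a and the dihydrofuran ring, and the exocyclic primary radical at C9 couples with the persistent nitroxide 15 to make C9–O. The closest known reaction type is the stannane/TEMPO aryl radical–alkene cyclisation with nitroxide capture that converts N-allyl and O-allyl 2-haloarenes into 3-(aminooxymethyl) indolines and dihydrobenzofurans. C3 is the only new stereocentre and is governed by C2: in the chair-like 5-exo transition state the C2 aryl group sits pseudo-equatorial, so C9 should end up trans to it (2R,3S), while the bonds at C2 are not involved. The step needs ring closure to beat capture of the aryl radical by nitroxide or stannane, which is secured by the short C7a–O1–C2 tether (among the fastest radical clocks) and by dosing both reagents in portions at high dilution, and a hydrogen shift from C2 would be a strained 1,4-transfer. Near diffusion-controlled coupling at C9 then forestalls hydrogen transfer, neophyl-type ring expansion and C2–C3 β-scission, and gives C9 at the alcohol oxidation level in masked form. The silyl and methyl ethers are inert to tin radicals, and because both ortho positions and the para position of the aryl ether are substituted no productive Claisen shift competes at 65 °C.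

Step 9
Reactants: 16 (2R,3S)-alkoxyamine with TBS-protected propanol
Product: 17 (2R,3S)-3-{7-methoxy-2-[3-methoxy-4-(TIPSO)phenyl]-3-[(2,2,6,6-tetramethylpiperidin-1-yl)oxymethyl]-2,3-dihydrobenzofuran-5-yl}propan-1-ol
Conditions: CSA (cat.), MeOH–CH2Cl2, 0 °C
Reagents that add atoms: none
Why: Acid-catalysed methanolysis cleaves a primary alkyl TBS ether much faster than an aryl TIPS ether and does not touch the alkoxyamine, so C9'–OH is freed while O–C9 stays masked.

Step 10
Reactants: 17 (2R,3S)-alkoxyamine propanol; 6 (E)-4-O-TIPS-ferulic acid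
Product: 18 (2R,3S)-alkoxyamine C9' 4-O-TIPS-ferulate
Conditions: DIC, DMAP (cat.), CH2Cl2, 0 °C to rt
Reagents that add atoms: none
Why: Steglich esterification of the only free hydroxyl group with a phenol-protected cinnamic acid is mild and leaves alkene geometry and both stereocentres untouched.

Step 11
Reactants: 18 (2R,3S)-alkoxyamine C9' 4-O-TIPS-ferulate
Product: 19 (2R,3S)-C9 alcohol C9' 4-O-TIPS-ferulate
Conditions: Zn dust, AcOH–THF–H2O (3:1:1), 60–70 °C
Reagents that add atoms: none
Why: Dissolving-metal reduction of the N–O bond with zinc in acetic acid releases C9–OH, and it is placed after removal of the acid-labile alkyl TBS group so that only acid-stable aryl TIPS ethers and a cinnamate beyond the reducing power of zinc are exposed.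

Step 12
Reactants: 19 (2R,3S)-C9 alcohol C9' 4-O-TIPS-ferulate; 12 (E)-4-O-TIPS-p-coumaric acid
Product: 20 tris-O-TIPS-boehmenan X
Conditions: DIC, DMAP (cat.), CH2Cl2, 0 °C to rt
Reagents that add atoms: none
Why: A second Steglich esterification acylates the single remaining primary alcohol at C9 under conditions too weakly basic to eliminate or epimerise at C3.

Step 13
Reactants: 20 tris-O-TIPS-boehmenan X
Product: 21 (+)-boehmenan X
Conditions: TBAF, AcOH (1:1, 3.5 equiv each), THF, 0 °C
Reagents that add atoms: none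
Why: Fluoride-induced desilylation of the three aryl TIPS ethers is fast at 0 °C, and the acetic acid buffer keeps the freed phenols protonated so that neither ester cleavage nor quinone-methide opening of the O1–C2 bond can set in.

**Compound list**
1 | dihydroconiferyl alcohol, 4-(3-hydroxypropyl)-2-methoxyphenol | COc1cc(CCCO)ccc1O | starting material
2 | 4-(3-hydroxypropyl)-2-iodo-6-methoxyphenol | COc1cc(CCCO)cc(I)c1O | intermediate
3 | 4-[3-(tert-butyldimethylsilyloxy)propyl]-2-iodo-6-methoxyphenol | COc1cc(CCCO[Si](C)(C)C(C)(C)C)cc(I)c1O | intermediate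
4 | (E)-ferulic acid | COc1cc(/C=C/C(=O)O)ccc1O | starting material
5 | triisopropylsilyl (E)-4-O-TIPS-ferulate | COc1cc(/C=C/C(=O)O[Si](C(C)C)(C(C)C)C(C)C)ccc1O[Si](C(C)C)(C(C)C)C(C)C | intermediate
6 | (E)-4-O-TIPS-ferulic acid | COc1cc(/C=C/C(=O)O)ccc1O[Si](C(C)C)(C(C)C)C(C)C | intermediate
7 | isobutyl carbonic mixed anhydride of 6 | COc1cc(/C=C/C(=O)OC(=O)OCC(C)C)ccc1O[Si](C(C)C)(C(C)C)C(C)C | intermediate
8 | (E)-4-O-TIPS-coniferyl alcohol | COc1cc(/C=C/CO)ccc1O[Si](C(C)C)(C(C)C)C(C)C | intermediate
9 | tert-butyl (E)-3-[3-methoxy-4-(triisopropylsilyloxy)phenyl]allyl carbonate | COc1cc(/C=C/COC(=O)OC(C)(C)C)ccc1O[Si](C(C)C)(C(C)C)C(C)C | intermediate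
10 | (E)-p-coumaric acid | O=C(O)/C=C/c1ccc(O)cc1 | starting material
11 | triisopropylsilyl (E)-4-O-TIPS-p-coumarate | O=C(O[Si](C(C)C)(C(C)C)C(C)C)/C=C/c1ccc(O[Si](C(C)C)(C(C)C)C(C)C)cc1 | intermediate
12 | (E)-4-O-TIPS-p-coumaric acid | O=C(O)/C=C/c1ccc(O[Si](C(C)C)(C(C)C)C(C)C)cc1 | intermediate
13 | lithium aryloxide of 3 | [Li+].COc1cc(CCCO[Si](C)(C)C(C)(C)C)cc(I)c1[O-] | intermediate
14 | (R)-2-iodo-6-methoxy-4-(3-TBSO-propyl)phenyl 1-[3-methoxy-4-(TIPSO)phenyl]allyl ether | CC(C)(C)[Si](C)(C)OCCCc1cc(OC)c(O[C@H](C=C)c2ccc(O[Si](C(C)C)(C(C)C)C(C)C)c(OC)c2)c(I)c1 | intermediate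
15 | TEMPO, 2,2,6,6-tetramethylpiperidin-1-oxyl | CC1(C)CCCC(C)(C)N1[O] | starting material
16 | (2R,3S)-trans-2-aryl-3-(tetramethylpiperidinyloxymethyl)-2,3-dihydrobenzofuran, C9' O-TBS, aryl O-TIPS | CC(C)(C)[Si](C)(C)OCCCc1cc(OC)c2c(c1)[C@@H](CON1C(C)(C)CCCC1(C)C)[C@H](c1ccc(O[Si](C(C)C)(C(C)C)C(C)C)c(OC)c1)O2 | intermediate
17 | (2R,3S)-alkoxyamine with free C9' propanol | OCCCc1cc(OC)c2c(c1)[C@@H](CON1C(C)(C)CCCC1(C)C)[C@H](c1ccc(O[Si](C(C)C)(C(C)C)C(C)C)c(OC)c1)O2 | intermediate
18 | (2R,3S)-alkoxyamine C9' (E)-4-O-TIPS-ferulate | COc1cc(/C=C/C(=O)OCCCc2cc(OC)c3c(c2)[C@@H](CON2C(C)(C)CCCC2(C)C)[C@H](c2ccc(O[Si](C(C)C)(C(C)C)C(C)C)c(OC)c2)O3)ccc1O[Si](C(C)C)(C(C)C)C(C)C | intermediate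
19 | (2R,3S)-C9 alcohol C9' (E)-4-O-TIPS-ferulate | COc1cc(/C=C/C(=O)OCCCc2cc(OC)c3c(c2)[C@@H](CO)[C@H](c2ccc(O[Si](C(C)C)(C(C)C)C(C)C)c(OC)c2)O3)ccc1O[Si](C(C)C)(C(C)C)C(C)C | intermediate
20 | tris-O-TIPS-boehmenan X | COc1cc(/C=C/C(=O)OCCCc2cc(OC)c3c(c2)[C@@H](COC(=O)/C=C/c2ccc(O[Si](C(C)C)(C(C)C)C(C)C)cc2)[C@H](c2ccc(O[Si](C(C)C)(C(C)C)C(C)C)c(OC)c2)O3)ccc1O[Si](C(C)C)(C(C)C)C(C)C | intermediate
21 | (+)-boehmenan X, (2R,3S) | COc1cc(/C=C/C(=O)OCCCc2cc(OC)c3c(c2)[C@@H](COC(=O)/C=C/c2ccc(O)cc2)[C@H](c2ccc(O)c(OC)c2)O3)ccc1O | target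

Total step count: 13. Longest linear sequence: 10 steps (4 → 6 → 8 → 9 → 14 → 16 → 17 → 18 → 19 → 20 → 21).

**Steps most likely to fail**

Step 7. The doubly ortho-substituted aryloxide may attack the substituted allyl terminus slowly, so that linear ether accumulates. The electron-rich branched ether may also re-ionise on the catalyst, which erodes enantiopurity.

Step 8. The nitroxide may drain the stannane through unproductive hydrogen transfer and Sn–O coupling before the iodide is consumed. It may also intercept the aryl radical before ring closure, and facial selectivity in the closure may be only moderate. The fallback keeps the same C3–C3a closure but lets dioxygen take the C9 radical, which removes the stannane–nitroxide cross-reaction and the later N–O cleavage and reverses the order of the esters. It sets out from 14 and rejoins at 20. Bu3SnH under a stream of dry air in toluene (oxygenative radical cyclisation, 0 °C to rt) should give the C9 hydroperoxide F1, which PPh3 reduces in the same flask to the C9 alcohol F2. DIC/DMAP with 12 gives the C9 coumarate F3, CSA in MeOH frees the propanol to give the hydroxy coumarate F4, and DIC/DMAP with 6 gives 20.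

Step 11. N–O reduction may be sluggish at temperatures the phenolic silyl ethers tolerate, and prolonged hot aqueous acid may strip those groups and expose phenols to the next acylation. The fallback cleaves the alkoxyamine oxidatively instead of reductively; it sets out from 18 and rejoins at 19. mCPBA (CH2Cl2, 0 °C) oxidises the nitrogen, and elimination then gives the trans C3 carbaldehyde F5. This is reduced at once with NaBH4 (THF–MeOH, −20 °C), before enolisation or ring opening can occur, to give 19.

**Further compounds**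
F1 | step 8 | (2R,3S)-3-(hydroperoxymethyl)dihydrobenzofuran, C9' O-TBS, aryl O-TIPS | CC(C)(C)[Si](C)(C)OCCCc1cc(OC)c2c(c1)[C@@H](COO)[C@H](c1ccc(O[Si](C(C)C)(C(C)C)C(C)C)c(OC)c1)O2
F2 | step 8 | (2R,3S)-3-(hydroxymethyl)dihydrobenzofuran, C9' O-TBS, aryl O-TIPS | CC(C)(C)[Si](C)(C)OCCCc1cc(OC)c2c(c1)[C@@H](CO)[C@H](c1ccc(O[Si](C(C)C)(C(C)C)C(C)C)c(OC)c1)O2
F3 | step 8 | (2R,3S)-C9 (E)-4-O-TIPS-p-coumarate, C9' O-TBS | CC(C)(C)[Si](C)(C)OCCCc1cc(OC)c2c(c1)[C@@H](COC(=O)/C=C/c1ccc(O[Si](C(C)C)(C(C)C)C(C)C)cc1)[C@H](c1ccc(O[Si](C(C)C)(C(C)C)C(C)C)c(OC)c1)O2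
F4 | step 8 | (2R,3S)-C9 (E)-4-O-TIPS-p-coumarate with free C9' propanol | OCCCc1cc(OC)c2c(c1)[C@@H](COC(=O)/C=C/c1ccc(O[Si](C(C)C)(C(C)C)C(C)C)cc1)[C@H](c1ccc(O[Si](C(C)C)(C(C)C)C(C)C)c(OC)c1)O2
F5 | step 11 | trans-2-aryl-2,3-dihydrobenzofuran-3-carbaldehyde C9' (E)-4-O-TIPS-ferulate | COc1cc(/C=C/C(=O)OCCCc2cc(OC)c3c(c2)[C@@H](C=O)[C@H](c2ccc(O[Si](C(C)C)(C(C)C)C(C)C)c(OC)c2)O3)ccc1O[Si](C(C)C)(C(C)C)C(C)C
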